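A small charge of racemization catalyst, 10 µM in alpha, 30 µM in gamma and 100 µM in delta, stands against 20 mM of each substrate, and you want to know what that charge does to the left-handed product.

    partner + left-handed substrate → left-handed product (k1 = 0.27 M⁻¹ min⁻¹)
    left-handed substrate + racemization catalyst ⇌ right-handed substrate + racemization catalyst, rate k2*[racemization catalyst]*[left-handed substrate] forward; the back reaction follows from the equilibrium constant (k2 = 150 M⁻¹ min⁻¹)
    solid reagent ⇌ partner, rate k3*(cs3 - [partner]) while solid is left; crystals form when [partner] > cs3 (cs3 = 2.5 mM, k3 = 0.0056 min⁻¹)
    partner + right-handed substrate → right-handed product (k4 = 0.089 M⁻¹ min⁻¹)
    partner → decomposed reagent (k5 = 0.015 min⁻¹)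

all flasks: left-handed substrate 20 mM; solid reagent 50.0 mM; right-handed substrate 20 mM; time 20 h
- alpha: racemization catalyst 10 µM
- gamma: racemization catalyst 30 µM
- delta: racemization catalyst 100 µM

- partner is single-handed; left-handed substrate and right-handed substrate are mirror images of each other, charged as a racemate, each of them at the stated concentration
- given per volume of solution although it is solid: solid reagent
- at the start none of the solid reagent is in solution
- "hardly changes" means that all values lie within two and a half points (for a concentration: within two and a half percent of the largest)
- run time (alpha): 20 h
- the handed part of partner does not stay in what it makes, so the products of the two hands are mirror images too

* [left-handed product] at the end for alpha, gamma, delta, in this order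
* how the row runs (rises all the way / falls, then rises / falls all the way / hardly changes / rises, then falls)

Take the racemate as the zero of your scale: with the hands held equal, the two products form in the selectivity factor of 3.03, and the catalyst can act on the left-handed product by way of the departure from that zero. You need the partner first. Dissolution feeds it while decomposition and the two couplings remove it, so with the substrates as charged it rests at a steady 0.504 mM, and the 13.4 mM dissolved in 20 h is less than the 50.0 mM of solid. This level contains no catalyst. The unequal couplings pull the hands apart, racemization closes the difference, and the two balance at 3.04% in alpha: this is the hand gap, the difference of the two coupling constants times c(partner), over 2 times the racemization constant times c(racemization catalyst), as a fraction of c(substrate). In alpha racemization runs ten times faster than the coupling drains the left-handed substrate, and the gap approaches that balance exponentially with a time constant of 5.56 h, shorter than the run. Delta, the neighbour, has a gap of 0.304%. The left-handed substrate thus sits 1.52% below the mean of the hands in alpha and 0.152% below it in delta, so 10.0 times the catalyst should buy about 1.37% of left-handed product. My flat-substrate figure is 3.27 mM, which I expect to be high, since the substrate falls during the run.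

The forecast, made apart from this, gave 3 mM, 3.04 mM and 3.05 mM, hardly changes, holding that “this rate is set by supply rather than by the catalyst”; its first value lies below my flat figure.

The simulation gives 3.01 mM, 3.03 mM and 3.04 mM: hardly changes.

In alpha, at 9.91 h, the left-handed substrate went to left-handed product at 0.092 of the rate at which it went to the right-handed substrate, counting the forward racemization step alone, and the hand gap of 3.04% stands against end readings of 89% left-handed and 91% right-handed substrate left of what was charged. In delta the gap of 0.304% stands against 90% left-handed and 90% right-handed substrate left at 20.0 h.

The numbers stand for no real mixture; what happens was integrated by code.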